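**Retrosynthetic overview**
- Target ⇒ Claisen–Schmidt condensation of the 8-acetyl-(3S)-chromanol with 4-hydroxybenzaldehyde (ring B is bought).
- 8-Acetylchromanol ⇒ one-pot benzannulation/cyclisation: Diels–Alder of an epoxide-bearing, 2-substituted Brassard-type diene with but-3-yn-2-one builds the benzene ring, and the phenol so formed opens the side-chain epoxide 6-endo to close the pyran ring.
- Diene ⇒ silyl ketene acetal of methyl 3-methoxybutenoate that has been α-alkylated with (S)-3,3-dimethylglycidyl triflate.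
- (S) centre ⇒ Sharpless epoxidation of prenol; this carbon becomes C3 and no bond to it is broken afterwards.
- Ring order: benzene ring A first, pyran ring second, both in step 4; no other step forms a ring.

Assumption: the SMILES is read as the (3S)-chromanol with an (E)-enone; the product ee is that of the step 1 epoxidation (about 90–95%), and 3, 7, 12, LDA and n-BuLi are bought.

**Step 1**
Reactants: 1 3-methylbut-2-en-1-ol (prenol)
Product: 2 [(2S)-3,3-dimethyloxiran-2-yl]methanol
Conditions: Ti(OiPr)4 (5 mol %), L-(+)-diethyl tartrate (6 mol %), t-BuOOH (2 equiv), 4 Å MS, CH2Cl2, −20 °C; non-aqueous work-up, distillation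
Reagents that add atoms: tert-butyl hydroperoxide, CC(C)(C)OO
Why: Katsuki–Sharpless asymmetric epoxidation of a primary allylic alcohol, in which the Ti–L-(+)-tartrate catalyst delivers oxygen to the face that gives the (2S)-epoxy alcohol (the same sense that turns geraniol into its (2S,3S)-epoxide), and this carbon becomes C3 of the chroman.

**Step 2**
Reactants: 2 [(2S)-3,3-dimethyloxiran-2-yl]methanol; 3 methyl (2E)-3-methoxybut-2-enoate
Product: 5 methyl 2-{[(2S)-3,3-dimethyloxiran-2-yl]methyl}-3-methoxybut-3-enoate, via epoxy triflate 4 (not isolated)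
Conditions: (a) 2, n-BuLi, THF, −78 °C, then Tf2O; (b) 3 (1.3 equiv), LDA (1.3 equiv), THF, −78 °C; (c) solution (a) into (b), −78 → −40 °C; pH 7 buffer
Reagents that add atoms: trifluoromethanesulfonic anhydride, O=S(=O)(OS(=O)(=O)C(F)(F)F)C(F)(F)F (its CF3SO2 group is carried only by 4)
Why: Deconjugative α-alkylation of an ester dienolate, in which the lithium dienolate of 3 reacts under kinetic control at Cα with the primary triflate by SN2 at CH2, so no bond to the epoxide stereocentre is touched and (S) is carried through, while the new α-centre (both epimers) is erased in step 3.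

**Step 3**
Reactants: 5 methyl 2-{[(2S)-3,3-dimethyloxiran-2-yl]methyl}-3-methoxybut-3-enoate
Product: 6 [(1,3-dimethoxy-2-{[(2S)-3,3-dimethyloxiran-2-yl]methyl}buta-1,3-dien-1-yl)oxy]trimethylsilane
Conditions: LDA (1.1 equiv), TMSCl (1.5 equiv, present from the start), THF, −78 → 0 °C; evaporate, pentane, filter; used crude
Reagents that add atoms: chlorotrimethylsilane, C[Si](C)(C)Cl
Why: α-Deprotonation and O-silylation (silyl ketene acetal formation with TMSCl as internal quench) give the 2-substituted Brassard-type diene, with the epoxide inert at −78 °C and no stereocentre formed.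

**Step 4**
Reactants: 6 [(1,3-dimethoxy-2-{[(2S)-3,3-dimethyloxiran-2-yl]methyl}buta-1,3-dien-1-yl)oxy]trimethylsilane; 7 but-3-yn-2-one
Product: 11 1-[(3S)-3-hydroxy-5-methoxy-2,2-dimethyl-3,4-dihydro-2H-chromen-8-yl]ethan-1-one, via cyclohexadiene cycloadduct 8 (not isolated), via aryl silyl ether 9 (not isolated), via epoxy phenol 10 (not isolated)
Conditions: 7 (1.2 equiv), PhMe, 0 → 60 °C; then CSA (0.2 equiv), CH2Cl2, 0 °C → rt
Reagents that add atoms: none
Why: Proposed new method: Brassard-type ketene acetal dienes are known to add to alkynones in a regioselective Diels–Alder reaction (nucleophilic C4 to the ynone β-carbon, so the acetyl group ends ortho to the silyloxy carbon) and to aromatise by loss of methanol, and here the liberated methanol and CSA then free the chelated phenol, which opens the protonated 2,2-dimethyloxirane 6-endo at its tertiary carbon, so that the benzene and pyran rings form in one pot while the C–O bond at the stereocentre is never broken and (S) is retained; the closest known reactions are the Brassard diene–alkyne benzannulation and the acid-catalysed cyclisation of epoxidised o-prenylphenols to 2,2-dimethylchroman-3-ols.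

**Step 5**
Reactants: 11 1-[(3S)-3-hydroxy-5-methoxy-2,2-dimethyl-3,4-dihydro-2H-chromen-8-yl]ethan-1-one; 12 4-hydroxybenzaldehyde
Product: 14 (2E)-1-[(3S)-3-hydroxy-5-methoxy-2,2-dimethyl-3,4-dihydro-2H-chromen-8-yl]-3-(4-hydroxyphenyl)prop-2-en-1-one, via aldol adduct 13 (not isolated)
Conditions: 12 (1.3 equiv), KOH (50% aq), EtOH, rt, 48 h; then 1 M HCl to pH 5
Reagents that add atoms: none
Why: Claisen–Schmidt (crossed aldol) condensation of the methyl ketone enolate with the non-enolisable aldehyde followed by E1cB loss of water gives the conjugated (E)-enone, while the C3 carbinol cannot epimerise and the ring-bound ether oxygen rules out flavanone closure.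

**Compound list**
1 | 3-methylbut-2-en-1-ol (prenol) | CC(C)=CCO | starting material
2 | [(2S)-3,3-dimethyloxiran-2-yl]methanol | OC[C@@H]1OC1(C)C | intermediate
3 | methyl (2E)-3-methoxybut-2-enoate | CO/C(C)=C/C(=O)OC | starting material
4 | [(2S)-3,3-dimethyloxiran-2-yl]methyl trifluoromethanesulfonate | O=S(=O)(OC[C@@H]1OC1(C)C)C(F)(F)F | intermediate
5 | methyl 2-{[(2S)-3,3-dimethyloxiran-2-yl]methyl}-3-methoxybut-3-enoate (both C2 epimers) | COC(=O)C(C[C@@H]1OC1(C)C)C(=C)OC | intermediate
6 | [(1,3-dimethoxy-2-{[(2S)-3,3-dimethyloxiran-2-yl]methyl}buta-1,3-dien-1-yl)oxy]trimethylsilane (E/Z at the ketene acetal) | COC(O[Si](C)(C)C)=C(C[C@@H]1OC1(C)C)C(=C)OC | intermediate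
7 | but-3-yn-2-one | CC(=O)C#C | starting material
8 | 1-(4,6-dimethoxy-5-{[(2S)-3,3-dimethyloxiran-2-yl]methyl}-6-[(trimethylsilyl)oxy]cyclohexa-1,4-dien-1-yl)ethan-1-one (both C6 epimers) | CC(=O)C1=CCC(OC)=C(C[C@@H]2OC2(C)C)C1(OC)O[Si](C)(C)C | intermediate
9 | 1-(3-{[(2S)-3,3-dimethyloxiran-2-yl]methyl}-4-methoxy-2-[(trimethylsilyl)oxy]phenyl)ethan-1-one | CC(=O)c1ccc(OC)c(C[C@@H]2OC2(C)C)c1O[Si](C)(C)C | intermediate
10 | 1-(3-{[(2S)-3,3-dimethyloxiran-2-yl]methyl}-2-hydroxy-4-methoxyphenyl)ethan-1-one | CC(=O)c1ccc(OC)c(C[C@@H]2OC2(C)C)c1O | intermediate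
11 | 1-[(3S)-3-hydroxy-5-methoxy-2,2-dimethyl-3,4-dihydro-2H-chromen-8-yl]ethan-1-one | COc1ccc(C(C)=O)c2c1C[C@H](O)C(C)(C)O2 | intermediate
12 | 4-hydroxybenzaldehyde | O=Cc1ccc(O)cc1 | starting material
13 | 3-hydroxy-1-[(3S)-3-hydroxy-5-methoxy-2,2-dimethyl-3,4-dihydro-2H-chromen-8-yl]-3-(4-hydroxyphenyl)propan-1-one (both carbinol epimers) | COc1ccc(C(=O)CC(O)c2ccc(O)cc2)c2c1C[C@H](O)C(C)(C)O2 | intermediate
14 | (2E)-1-[(3S)-3-hydroxy-5-methoxy-2,2-dimethyl-3,4-dihydro-2H-chromen-8-yl]-3-(4-hydroxyphenyl)prop-2-en-1-one | COc1ccc(C(=O)/C=C/c2ccc(O)cc2)c2c1C[C@H](O)C(C)(C)O2 | target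

**Total step count:** 5 (the crude diene from step 3 goes straight into step 4).
**Longest linear sequence:** 5 (1 → 2 → 5 → 6 → 11 → 14).

**Three steps most likely to fail**

Step 2. The dienolate may alkylate at Cγ or at oxygen instead of Cα, and triflate 4 is labile. The fallback sets out from 2 and comes back to the route at 6. 2 is converted into 4 as before, and 4 C-alkylates the sodium enolate of methyl acetoacetate (NaH, THF, 0 °C), a 1,3-dicarbonyl nucleophile with a single carbon site, to give methyl 2-{[(2S)-3,3-dimethyloxiran-2-yl]methyl}-3-oxobutanoate F1. O-Methylation of its potassium enolate (KH, 18-crown-6, THF, then Me2SO4) gives the enol ether methyl 2-{[(2S)-3,3-dimethyloxiran-2-yl]methyl}-3-methoxybut-2-enoate F2 (E/Z mixture). γ-Deprotonation and O-silylation of F2 (LDA, TMSCl, THF, −78 °C) then give diene 6.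

Step 4. The epoxide may be intercepted by methanol or close 5-exo to the dihydrobenzofuran, or the crowded diene may add sluggishly. The fallback sets out from 3 and comes back to the route at 10, which the CSA half of step 4 closes to 11; the oxygen is put on only after the arene is built.
- α-Prenylation of the dienolate of 3 (LDA, THF, −78 °C; 1-bromo-3-methylbut-2-ene) gives methyl 3-methoxy-2-(3-methylbut-2-en-1-yl)but-3-enoate F3.
- LDA/TBSCl (THF–DMPU) gives the diene tert-butyl{[1,3-dimethoxy-2-(3-methylbut-2-en-1-yl)buta-1,3-dien-1-yl]oxy}dimethylsilane F4.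
- Cycloaddition with 7 (PhMe, 60–80 °C) gives the adduct 1-{6-[(tert-butyldimethylsilyl)oxy]-4,6-dimethoxy-5-(3-methylbut-2-en-1-yl)cyclohexa-1,4-dien-1-yl}ethan-1-one F5, which loses methanol on heating to the aryl silyl ether 1-{2-[(tert-butyldimethylsilyl)oxy]-4-methoxy-3-(3-methylbut-2-en-1-yl)phenyl}ethan-1-one F6.
- Shi epoxidation with the enantiomer of the fructose-derived ketone (Oxone, K2CO3 buffer, MeCN–DMM–H2O, 0 °C) gives the (S)-epoxide 1-(2-[(tert-butyldimethylsilyl)oxy]-3-{[(2S)-3,3-dimethyloxiran-2-yl]methyl}-4-methoxyphenyl)ethan-1-one F7.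
- TBAF/AcOH then releases 10.

Step 5. The phenoxide of 12 is a poor aldol acceptor, so conversion can stall. The fallback sets out from 11 and comes back at 14. Condensation of 11 with bought 4-(methoxymethoxy)benzaldehyde (KOH, EtOH, rt) gives the MOM ether (2E)-1-[(3S)-3-hydroxy-5-methoxy-2,2-dimethyl-3,4-dihydro-2H-chromen-8-yl]-3-[4-(methoxymethoxy)phenyl]prop-2-en-1-one F8, and HCl in MeOH (rt) removes the acetal to give 14.

**Further compounds**
F1 | step 2 | methyl 2-{[(2S)-3,3-dimethyloxiran-2-yl]methyl}-3-oxobutanoate | COC(=O)C(C[C@@H]1OC1(C)C)C(C)=O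
F2 | step 2 | methyl 2-{[(2S)-3,3-dimethyloxiran-2-yl]methyl}-3-methoxybut-2-enoate (E/Z mixture) | COC(=O)C(C[C@@H]1OC1(C)C)=C(C)OC
F3 | step 4 | methyl 3-methoxy-2-(3-methylbut-2-en-1-yl)but-3-enoate | COC(=O)C(CC=C(C)C)C(=C)OC
F4 | step 4 | tert-butyl{[1,3-dimethoxy-2-(3-methylbut-2-en-1-yl)buta-1,3-dien-1-yl]oxy}dimethylsilane | COC(O[Si](C)(C)C(C)(C)C)=C(CC=C(C)C)C(=C)OC
F5 | step 4 | 1-{6-[(tert-butyldimethylsilyl)oxy]-4,6-dimethoxy-5-(3-methylbut-2-en-1-yl)cyclohexa-1,4-dien-1-yl}ethan-1-one | CC(=O)C1=CCC(OC)=C(CC=C(C)C)C1(OC)O[Si](C)(C)C(C)(C)C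
F6 | step 4 | 1-{2-[(tert-butyldimethylsilyl)oxy]-4-methoxy-3-(3-methylbut-2-en-1-yl)phenyl}ethan-1-one | CC(=O)c1ccc(OC)c(CC=C(C)C)c1O[Si](C)(C)C(C)(C)C
F7 | step 4 | 1-(2-[(tert-butyldimethylsilyl)oxy]-3-{[(2S)-3,3-dimethyloxiran-2-yl]methyl}-4-methoxyphenyl)ethan-1-one | CC(=O)c1ccc(OC)c(C[C@@H]2OC2(C)C)c1O[Si](C)(C)C(C)(C)C
F8 | step 5 | (2E)-1-[(3S)-3-hydroxy-5-methoxy-2,2-dimethyl-3,4-dihydro-2H-chromen-8-yl]-3-[4-(methoxymethoxy)phenyl]prop-2-en-1-one | COc1ccc(C(=O)/C=C/c2ccc(OCOC)cc2)c2c1C[C@H](O)C(C)(C)O2
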